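**Strategy.** The 2,2-dimethyl-2H-pyran ring (O1, C2, C3, C4, C4a, C8a) is not closed directly; it is grown from a 2-isopropenyl-2,3-dihydrobenzofuran by a one-carbon ring expansion. The key step exploits the fact that O1 lies para to the C6 benzoyl carbonyl and is therefore a vinylogous carboxylate leaving group. Pd(0) ionises the allylic C–O1 bond, the π-allyl intermediate sheds a benzylic hydrogen to open the furan ring, and the Pd–H so formed adds back at the terminal CH2, so that O1 closes on the former isopropenyl carbon, now the gem-dimethyl C2. The precursor is made without protecting groups from 2,3′,4,6-tetrahydroxybenzophenone by C-prenylation and a Nickl annulation with isoprene dibromide.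

Key step: step 4

Remark: the target has no stereocentre and no stereogenic double bond; it is achiral, so no absolute stereocontrol is needed. The one stereocentre that appears on the way (C2 of 9) is racemic and is erased in step 4.

Step 1
Reactants: 1 phloroglucinol; 2 3-hydroxybenzonitrile
Product: 4 (3-hydroxyphenyl)(2,4,6-trihydroxyphenyl)methanone, via ketiminium chloride 3 (not isolated)
Conditions: ZnCl2 (cat.), HCl (g), Et2O, 0 °C to rt; then H2O, reflux
Reagents that add atoms: water, O; hydrogen chloride, Cl (its chloride is found only in 3)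
Why: Houben–Hoesch acylation, in which the HCl/ZnCl2-activated nitrile attacks the very electron-rich phloroglucinol ring (one kind of C–H by symmetry), the deactivated ketiminium salt stops at mono-acylation, and hydrolysis gives the ketone; no stereocentre is formed.

Step 2
Reactants: 4 (3-hydroxyphenyl)(2,4,6-trihydroxyphenyl)methanone; 5 prenyl bromide
Product: 6 (3-hydroxyphenyl)[2,4,6-trihydroxy-3-(3-methylbut-2-en-1-yl)phenyl]methanone
Conditions: KOH (1.0 equiv), H2O, 0 °C to rt
Reagents that add atoms: none
Why: C-prenylation of an acylphloroglucinol phenolate, in which one equivalent of base should ionise only the 4-OH para to the carbonyl (a vinylogous acid, more acidic than the 3′-OH) and this ambident anion reacts in water with the soft allylic bromide at the ring carbon next to it (C3 and C5 are equivalent); no stereocentre is formed.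

Step 3
Reactants: 6 (3-hydroxyphenyl)[2,4,6-trihydroxy-3-(3-methylbut-2-en-1-yl)phenyl]methanone; 7 (E)-1,4-dibromo-2-methylbut-2-ene
Product: 9 rac-[4,6-dihydroxy-7-(3-methylbut-2-en-1-yl)-2-(prop-1-en-2-yl)-2,3-dihydro-1-benzofuran-5-yl](3-hydroxyphenyl)methanone, via allylic bromide 8 (not isolated)
Conditions: 7 (1.3 equiv), KOH (2 × 1.0 equiv, second portion after the C-alkylation), THF–H2O, 0 to 40 °C
Reagents that add atoms: none
Why: Nickl-type dihydrobenzofuran annulation, in which the phenolate is C-alkylated at its only free ring position by the less hindered CH2Br terminus of the dibromide and the regenerated 4-phenolate (para to C=O, the most acidic OH) closes by 5-exo-trig SN2′ displacement of the second bromide; the new stereocentre C2 forms as a racemate, which does not matter because step 4 destroys it.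

Step 4
Reactants: 9 rac-[4,6-dihydroxy-7-(3-methylbut-2-en-1-yl)-2-(prop-1-en-2-yl)-2,3-dihydro-1-benzofuran-5-yl](3-hydroxyphenyl)methanone
Product: 11 [5,7-dihydroxy-2,2-dimethyl-8-(3-methylbut-2-en-1-yl)-2H-chromen-6-yl](3-hydroxyphenyl)methanone, via dienylphenol 10 (not isolated)
Conditions: Pd(PPh3)4 (5 mol%), PhCO2H (20 mol%), 1,4-dioxane, 100 °C
Reagents that add atoms: none
Why: Proposed new method: Pd(0) ionises the allylic C2–O1 bond of 9 (O1 is para to the benzoyl C=O, so the leaving group is a vinylogous carboxylate), the π-allylpalladium phenoxide loses a benzylic hydrogen from C3 to give dienylphenol 10 and a Pd–H species (kept alive by benzoic acid), Pd–H adds to the terminal CH2 of the diene to give the 1,1-dimethyl-3-aryl π-allyl, and O1 then bonds to its tertiary terminus, which makes the old exocyclic carbon C2 and the old C2 and C3 the C3=C4 of the chromene. The closest known reactions are the Pd-catalysed 1,4-elimination of allylic aryl ethers to 1,3-dienes, the Pd(0)/carboxylic acid hydroalkoxylation of 1,3-dienes and the Pd-catalysed formation of aryl 1,1-dimethylallyl ethers, but their merger into a redox-neutral 1,2-oxygen shift that expands a 2-alkenyl-2,3-dihydrobenzofuran to a 2H-chromene is not known. The one ring that is closed, the 2H-pyran, forms by 6-endo-trig attack of O1 on the CMe2 terminus of the allyl unit, closure at the benzylic terminus being impossible (four-membered ring). No stereocentre is created, and the racemic C2 of 9 ends as the sp2 carbon C3. The step needs reclosure by O1 and not by the chelated 5-OH, which is secured because the departing oxygen is the most acidic one and keeps the negative charge, and it needs the six-membered ring to win over return to 9 or closure to the seven-membered allyl ether, which is secured because those ethers are re-ionised by Pd(0) while the chromene with its styrenic C3=C4 bond is the expected thermodynamic sink; the prenyl group and the free phenols are inert to Pd(0) and a weak acid.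

**Compound list**

1 | phloroglucinol (benzene-1,3,5-triol) | Oc1cc(O)cc(O)c1 | starting material
2 | 3-hydroxybenzonitrile | N#Cc1cccc(O)c1 | starting material
3 | (3-hydroxyphenyl)(2,4,6-trihydroxyphenyl)methaniminium chloride | [Cl-].[NH2+]=C(c1cccc(O)c1)c1c(O)cc(O)cc1O | intermediate
4 | (3-hydroxyphenyl)(2,4,6-trihydroxyphenyl)methanone (2,3′,4,6-tetrahydroxybenzophenone) | O=C(c1cccc(O)c1)c1c(O)cc(O)cc1O | intermediate
5 | prenyl bromide (1-bromo-3-methylbut-2-ene) | CC(C)=CCBr | starting material
6 | (3-hydroxyphenyl)[2,4,6-trihydroxy-3-(3-methylbut-2-en-1-yl)phenyl]methanone | CC(C)=CCc1c(O)cc(O)c(C(=O)c2cccc(O)c2)c1O | intermediate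
7 | (E)-1,4-dibromo-2-methylbut-2-ene (isoprene dibromide) | BrC/C(C)=C/CBr | starting material
8 | {3-[(2E)-4-bromo-3-methylbut-2-en-1-yl]-2,4,6-trihydroxy-5-(3-methylbut-2-en-1-yl)phenyl}(3-hydroxyphenyl)methanone | CC(C)=CCc1c(O)c(C/C=C(\C)CBr)c(O)c(C(=O)c2cccc(O)c2)c1O | intermediate
9 | rac-[4,6-dihydroxy-7-(3-methylbut-2-en-1-yl)-2-(prop-1-en-2-yl)-2,3-dihydro-1-benzofuran-5-yl](3-hydroxyphenyl)methanone (racemic at C2) | CC(C)=CCc1c(O)c(C(=O)c2cccc(O)c2)c(O)c2c1OC(C(C)=C)C2 | intermediate
10 | (3-hydroxyphenyl){2,4,6-trihydroxy-3-[(1E)-3-methylbuta-1,3-dien-1-yl]-5-(3-methylbut-2-en-1-yl)phenyl}methanone | CC(C)=CCc1c(O)c(C(=O)c2cccc(O)c2)c(O)c(/C=C/C(C)=C)c1O | intermediate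
11 | [5,7-dihydroxy-2,2-dimethyl-8-(3-methylbut-2-en-1-yl)-2H-chromen-6-yl](3-hydroxyphenyl)methanone (achiral) | CC(C)=CCc1c(O)c(C(=O)c2cccc(O)c2)c(O)c2c1OC(C)(C)C=C2 | target

**Total step count:** 4
**Longest linear sequence:** 4 steps (1 → 4 → 6 → 9 → 11)

**Steps most likely to fail**

Step 4 (Proposed new method). The π-allylpalladium phenoxide may collapse back to 9, or to the seven-membered allyl aryl ether, faster than it loses the benzylic hydrogen. The open diene 10 may accumulate without closing. Pd–H may also walk the isopropenyl double bond into the furan ring and aromatise it to a 2-isopropylbenzofuran, which is probably more stable than the chromene. The fallback uses known chemistry, sets out from 6 and comes back at 11. The most acidic 4-OH of 6 would be O-alkylated with 3-chloro-3-methylbut-1-yne (K2CO3, KI, CuI cat., acetone, 50 °C) to give {2,6-dihydroxy-4-[(2-methylbut-3-yn-2-yl)oxy]-3-(3-methylbut-2-en-1-yl)phenyl}(3-hydroxyphenyl)methanone F1. Heating F1 (N,N-diethylaniline, 130 °C) should give 11 by aromatic propargyl Claisen rearrangement to the only free ortho carbon, [1,5]-H shift and oxa-6π electrocyclisation. This fallback closes the pyran ring directly in its final size and gives up the ring-expansion design; it is a reserve only.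

Step 3. The phenolate may attack through the more hindered CH2Br terminus, which would lead to the 2-methyl-2-vinyl isomer. It may be O-alkylated instead of C-alkylated, two phenolates may be cross-linked by the bifunctional bromide, and the ring may be closed by the chelated 6-OH instead of the 4-OH. The fallback sets out from 6 and comes back at 9. A second C-prenylation of 6 with 5 (KOH, 1.0 equiv, H2O, 0 °C) would give (3-hydroxyphenyl)[2,4,6-trihydroxy-3,5-bis(3-methylbut-2-en-1-yl)phenyl]methanone F2, in which the two prenyl groups are equivalent. A Pd(II)-catalysed aerobic oxidative cyclisation of the Hosokawa–Murahashi type (Pd(OAc)2 10 mol%, Cu(OAc)2 cat., O2, MeOH–H2O, 40 °C) should then give 9 by 5-exo oxypalladation by the 4-OH and β-hydride elimination towards a methyl group. Here the C–O bond is made by oxypalladation of a prenyl group already in place and not by SN2′ displacement.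

Step 2. Alkylation may run on to the 3,5-diprenyl and the dearomatised 3,3-diprenyl compounds, and O-prenylation may compete, also at the 3′-OH. The fallback sets out from 4 and comes back at 6. The 4-OH of 4 would be etherified with 3-chloro-3-methylbut-1-yne (K2CO3, KI, CuI cat., acetone, 50 °C) to give {2,6-dihydroxy-4-[(2-methylbut-3-yn-2-yl)oxy]phenyl}(3-hydroxyphenyl)methanone F3. Lindlar semi-hydrogenation (H2, Pd/CaCO3–Pb, quinoline, EtOAc, rt) would give the 1,1-dimethylallyl ether {2,6-dihydroxy-4-[(2-methylbut-3-en-2-yl)oxy]phenyl}(3-hydroxyphenyl)methanone F4. Its aromatic Claisen rearrangement (toluene, 110 °C) should place exactly one prenyl group on the carbon ortho to the 4-OH and give 6.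

**Further compounds**

F1 | step 4 | {2,6-dihydroxy-4-[(2-methylbut-3-yn-2-yl)oxy]-3-(3-methylbut-2-en-1-yl)phenyl}(3-hydroxyphenyl)methanone | CC(C)=CCc1c(OC(C)(C)C#C)cc(O)c(C(=O)c2cccc(O)c2)c1O
F2 | step 3 | (3-hydroxyphenyl)[2,4,6-trihydroxy-3,5-bis(3-methylbut-2-en-1-yl)phenyl]methanone | CC(C)=CCc1c(O)c(CC=C(C)C)c(O)c(C(=O)c2cccc(O)c2)c1O
F3 | step 2 | {2,6-dihydroxy-4-[(2-methylbut-3-yn-2-yl)oxy]phenyl}(3-hydroxyphenyl)methanone | C#CC(C)(C)Oc1cc(O)c(C(=O)c2cccc(O)c2)c(O)c1
F4 | step 2 | {2,6-dihydroxy-4-[(2-methylbut-3-en-2-yl)oxy]phenyl}(3-hydroxyphenyl)methanone | C=CC(C)(C)Oc1cc(O)c(C(=O)c2cccc(O)c2)c(O)c1
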